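**Plan**
Numbering: lactone ring O1, C2(=O), C3(Me), C4(OH), C5. The chain C6–C18 runs from C5 to C3 of the furan ring.
Cuts, in retrosynthetic order: C3–C4 (Dieckmann), C5–O (enolate oxidation), C5–C6 (orthoester Claisen), C7–C8 (Grignard), C9–C10 (orthoester Claisen), C11–C12 (Grignard), C13=C14 (Wittig), C18–furan (Suzuki–Miyaura), C15–C16 (allylation).
Enabling feature: the E-trisubstituted C11=C12 alkene is the inner end of the C11–C14 diene and is followed by the C10–C9 ethylene and carbonyl-level C8. This γ,δ-unsaturated ester pattern maps onto a C12 carbinol flanked by an isopropenyl and an E-alkenyl group.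
Forward, the chain grows linearly from the purchased furan ring towards C4. The tetronic acid ring is the only ring formed and closes in the last step.
C15 (S) comes from allylation and C5 (R) from hydroxylation of (R)-4-benzyloxazolidinone imide enolates. E-C13=C14 comes from a stabilised ylide, and E-C11=C12 and E-C7=C8 from chair Claisen transition states.

Key step: step 7

Remark: the two isopropenyl carbinols of the route are carried as mixtures of epimers at the hydroxyl-bearing carbon, because that centre is erased in the following step. The target is written as its 4-hydroxy enol tautomer.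

Step 1
Reactants: 1 (4R)-4-benzyl-3-propanoyl-1,3-oxazolidin-2-one; 2 allyl iodide
Product: 4 (4R)-4-benzyl-3-[(2S)-2-methylpent-4-enoyl]-1,3-oxazolidin-2-one, via sodium Z-enolate 3 (not isolated)
Conditions: NaN(SiMe3)2, THF, −78 °C; then 2, −78 to −45 °C
Reagents that add atoms: allyl iodide 2, C=CCI; NaN(SiMe3)2, C[Si](C)(C)[N-][Si](C)(C)C.[Na+] (sodium in 3 only)
Why: Evans asymmetric alkylation: sodium chelation between the enolate and carbamate oxygens fixes Z-enolate 3 in one rotamer, the C4 benzyl group blocks one face, and the reactive allylic iodide enters from the other, which sets the future C15 with S configuration.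

Step 2
Reactants: 4 (4R)-4-benzyl-3-[(2S)-2-methylpent-4-enoyl]-1,3-oxazolidin-2-one
Product: 5 (2S)-N-methoxy-N,2-dimethylpent-4-enamide
Conditions: MeONHMe·HCl, AlMe3, CH2Cl2, 0 °C to rt
Reagents that add atoms: N,O-dimethylhydroxylamine hydrochloride, CNOC.Cl
Why: Weinreb aminolysis with the aluminium amide formed from AlMe3 and the amine salt attacks the exocyclic imide carbonyl under non-basic conditions, so the α-stereocentre and the terminal alkene are left unchanged.

Step 3
Reactants: 5 (2S)-N-methoxy-N,2-dimethylpent-4-enamide; 6 3-bromofuran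
Product: 8 (2S)-5-(furan-3-yl)-N-methoxy-N,2-dimethylpentanamide, via B-alkyl-9-BBN adduct 7 (not isolated)
Conditions: 9-BBN-H, THF, 0 °C to rt; then 6, PdCl2(dppf) (5 mol %), aq. K3PO4, DMF, 50 °C
Reagents that add atoms: 3-bromofuran 6, Brc1ccoc1; 9-BBN-H, [H]B1C2CCCC1CCC2 (boron fragment in 7 only)
Why: Anti-Markovnikov hydroboration of the monosubstituted alkene followed by B-alkyl Suzuki–Miyaura coupling with the heteroaryl bromide forms the C18–furan bond, the tertiary amide being inert to 9-BBN-H at room temperature and its α-proton too weakly acidic to exchange with aqueous phosphate.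

Step 4
Reactants: 8 (2S)-5-(furan-3-yl)-N-methoxy-N,2-dimethylpentanamide
Product: 9 (2S)-5-(furan-3-yl)-2-methylpentanal
Conditions: i-Bu2AlH, THF, −78 °C; aq. potassium sodium tartrate
Reagents that add atoms: none
Why: Weinreb amide reduction: chelation of aluminium by the N-methoxy oxygen holds the substrate at the aldehyde oxidation level until the cold quench, so neither over-reduction nor epimerisation of C15 is expected, and 9 is used at once without chromatography.

Step 5
Reactants: 9 (2S)-5-(furan-3-yl)-2-methylpentanal; 10 (triphenylphosphoranylidene)acetaldehyde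
Product: 11 (2E,4S)-7-(furan-3-yl)-4-methylhept-2-enal
Conditions: 10 (1.3 equiv), toluene, 80 °C
Reagents that add atoms: (triphenylphosphoranylidene)acetaldehyde 10, O=CC=P(c1ccccc1)(c1ccccc1)c1ccccc1
Why: Wittig olefination with a stabilised formylmethylene ylide is E-selective, needs no added base that could epimerise C15, and the product enal is less electrophilic than the saturated aldehyde 9, which limits a second homologation.

Step 6
Reactants: 11 (2E,4S)-7-(furan-3-yl)-4-methylhept-2-enal; 12 isopropenylmagnesium bromide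
Product: 13 (4E,6S)-9-(furan-3-yl)-2,6-dimethylnona-1,4-dien-3-ol (both C3 epimers)
Conditions: 12, THF, −78 °C; sat. aq. NH4Cl
Reagents that add atoms: isopropenylmagnesium bromide 12, C=C(C)[Mg]Br
Why: Grignard 1,2-addition to an enal at low temperature forms C11–C12; the carbinol centre C12 arises without control, which is harmless because step 7 erases it.

Step 7
Reactants: 13 (4E,6S)-9-(furan-3-yl)-2,6-dimethylnona-1,4-dien-3-ol; 14 triethyl orthoacetate
Product: 17 ethyl (4E,6E,8S)-11-(furan-3-yl)-4,8-dimethylundeca-4,6-dienoate, via mixed orthoester 15 (not isolated), via ketene acetal 16 (not isolated)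
Conditions: 14 (excess), EtCO2H (10 mol %), 138 °C, EtOH distilled off
Reagents that add atoms: triethyl orthoacetate 14, CCOC(C)(OCC)OCC
Why: Propionic acid catalyses exchange of one ethoxy group of 14 for the C12 alkoxy group (15), and loss of a second ethanol gives ketene acetal 16, whose CH2 terminus (C9) bonds to the methylene terminus C10 of the isopropenyl arm in a concerted chair [3,3] shift while the C12–O bond breaks and C11=C12 forms. The closest known reaction type is the Johnson orthoester Claisen rearrangement of secondary isopropenyl carbinols and of divinyl carbinols to E-γ,δ-unsaturated esters. No ring is closed and no stereocentre is created; the C12 carbinol centre is destroyed, so both epimers of 13 converge on one product, and C15 lies outside the six-atom array and is untouched. E geometry at C11=C12 follows from the chair in which the C13 alkenyl substituent on C12 is equatorial, because the axial alternative suffers a 1,3-diaxial contact with the ethoxy group of the ketene acetal, and the C13=C14 alkene is a spectator that keeps its E geometry. The step needs regioselection between the two allyl arms: C10 is an unsubstituted CH2, whereas C14 is a substituted carbon flanked by the branched C15, so bond formation at C10 has the lower barrier. The weak acid in catalytic amount and the continuous removal of ethanol hold back ionisation of the doubly allylic C12–O bond and attack on the furan.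

Step 8
Reactants: 17 ethyl (4E,6E,8S)-11-(furan-3-yl)-4,8-dimethylundeca-4,6-dienoate
Product: 18 (4E,6E,8S)-11-(furan-3-yl)-4,8-dimethylundeca-4,6-dienal
Conditions: i-Bu2AlH (1.05 equiv), CH2Cl2, −78 °C; aq. potassium sodium tartrate
Reagents that add atoms: none
Why: Partial reduction of an ester with one equivalent of i-Bu2AlH at −78 °C in a non-coordinating solvent stops at the aldehyde after the cold quench, and diene, furan and C15 are inert to the hydride.

Step 9
Reactants: 18 (4E,6E,8S)-11-(furan-3-yl)-4,8-dimethylundeca-4,6-dienal; 12 isopropenylmagnesium bromide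
Product: 19 (6E,8E,10S)-13-(furan-3-yl)-2,6,10-trimethyltrideca-1,6,8-trien-3-ol (both C3 epimers)
Conditions: 12, THF, −78 °C; sat. aq. NH4Cl
Reagents that add atoms: isopropenylmagnesium bromide 12, C=C(C)[Mg]Br
Why: Grignard addition to an unhindered aliphatic aldehyde forms C7–C8; both C8 epimers are accepted because the centre disappears in step 10.

Step 10
Reactants: 19 (6E,8E,10S)-13-(furan-3-yl)-2,6,10-trimethyltrideca-1,6,8-trien-3-ol; 14 triethyl orthoacetate
Product: 22 ethyl (4E,8E,10E,12S)-15-(furan-3-yl)-4,8,12-trimethylpentadeca-4,8,10-trienoate, via mixed orthoester 20 (not isolated), via ketene acetal 21 (not isolated)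
Conditions: 14 (excess), EtCO2H (10 mol %), 138 °C, EtOH distilled off
Reagents that add atoms: triethyl orthoacetate 14, CCOC(C)(OCC)OCC
Why: Johnson–Claisen rearrangement of a secondary isopropenyl carbinol forms C5–C6, and the chair with the C9 chain equatorial, free of the 1,3-diaxial contact with the ethoxy group, gives the E-C7=C8 alkene from either epimer, the temperature being well below that needed for sigmatropic hydrogen shifts in the diene.

Step 11
Reactants: 22 ethyl (4E,8E,10E,12S)-15-(furan-3-yl)-4,8,12-trimethylpentadeca-4,8,10-trienoate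
Product: 23 (4E,8E,10E,12S)-15-(furan-3-yl)-4,8,12-trimethylpentadeca-4,8,10-trienoic acid
Conditions: LiOH, THF/MeOH/H2O, rt; then 1 M HCl to pH 4, 0 °C
Reagents that add atoms: lithium hydroxide, [Li+].[OH-]
Why: Saponification of an unhindered ethyl ester; no stereocentre is α to the carbonyl, and the brief, cold and mildly acidic work-up spares the furan.

Step 12
Reactants: 23 (4E,8E,10E,12S)-15-(furan-3-yl)-4,8,12-trimethylpentadeca-4,8,10-trienoic acid; 24 (4R)-4-benzyl-1,3-oxazolidin-2-one
Product: 26 (4R)-4-benzyl-3-[(4E,8E,10E,12S)-15-(furan-3-yl)-4,8,12-trimethylpentadeca-4,8,10-trienoyl]-1,3-oxazolidin-2-one, via mixed pivalic anhydride 25 (not isolated)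
Conditions: t-BuCOCl, Et3N, THF, −20 °C; then LiCl, 24, −20 °C to rt
Reagents that add atoms: (4R)-4-benzyl-1,3-oxazolidin-2-one 24, O=C1OC[C@@H](Cc2ccccc2)N1; pivaloyl chloride, CC(C)(C)C(=O)Cl (atoms stay in 25 only)
Why: N-Acylation of an oxazolidinone by the mixed-anhydride method: LiCl and Et3N activate 24 without strong base, and the nitrogen attacks the unhindered carbonyl of 25 rather than the pivaloyl one.

Step 13
Reactants: 26 (4R)-4-benzyl-3-[(4E,8E,10E,12S)-15-(furan-3-yl)-4,8,12-trimethylpentadeca-4,8,10-trienoyl]-1,3-oxazolidin-2-one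
Product: 28 (4R)-4-benzyl-3-[(2R,4E,8E,10E,12S)-15-(furan-3-yl)-2-hydroxy-4,8,12-trimethylpentadeca-4,8,10-trienoyl]-1,3-oxazolidin-2-one, via sodium Z-enolate 27 (not isolated)
Conditions: NaN(SiMe3)2, THF, −78 °C; 2-(phenylsulfonyl)-3-phenyloxaziridine, −78 °C; AcOH, −78 °C
Reagents that add atoms: 2-(phenylsulfonyl)-3-phenyloxaziridine, O=S(=O)(c1ccccc1)N1OC1c1ccccc1; NaN(SiMe3)2, C[Si](C)(C)[N-][Si](C)(C)C.[Na+] (sodium in 27 only)
Why: Davis oxidation of a chiral imide enolate: the chelated Z-enolate 27 receives the electrophilic oxaziridine oxygen on the face opposite the benzyl group, which sets C5 as R, the alkenes and the furan do not react with the oxaziridine at −78 °C, and the cold acid quench stops the new alkoxide from attacking the carbamate carbonyl.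

Step 14
Reactants: 28 (4R)-4-benzyl-3-[(2R,4E,8E,10E,12S)-15-(furan-3-yl)-2-hydroxy-4,8,12-trimethylpentadeca-4,8,10-trienoyl]-1,3-oxazolidin-2-one
Product: 29 methyl (2R,4E,8E,10E,12S)-15-(furan-3-yl)-2-hydroxy-4,8,12-trimethylpentadeca-4,8,10-trienoate
Conditions: Mg(OMe)2, MeOH/THF, 0 °C; sat. aq. NH4Cl
Reagents that add atoms: magnesium methoxide, [Mg+2].[O-]C.[O-]C
Why: Magnesium alkoxide transesterification of an α-hydroxy imide: magnesium bound to the hydroxyl and the exocyclic carbonyl directs methoxide to that carbonyl, and the weakly basic medium at 0 °C leaves C5 configurationally intact.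

Step 15
Reactants: 29 methyl (2R,4E,8E,10E,12S)-15-(furan-3-yl)-2-hydroxy-4,8,12-trimethylpentadeca-4,8,10-trienoate; 30 propanoyl chloride
Product: 31 methyl (2R,4E,8E,10E,12S)-15-(furan-3-yl)-4,8,12-trimethyl-2-(propanoyloxy)pentadeca-4,8,10-trienoate
Conditions: 30, pyridine, DMAP (cat.), CH2Cl2, 0 °C
Reagents that add atoms: propanoyl chloride 30, CCC(=O)Cl
Why: Standard O-acylation (esterification) of a secondary alcohol with an acid chloride under mild amine base, which breaks no bond at C5.

Step 16
Reactants: 31 methyl (2R,4E,8E,10E,12S)-15-(furan-3-yl)-4,8,12-trimethyl-2-(propanoyloxy)pentadeca-4,8,10-trienoate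
Product: 33 (5R)-5-[(2E,6E,8E,10S)-13-(furan-3-yl)-2,6,10-trimethyltrideca-2,6,8-trien-1-yl]-4-hydroxy-3-methylfuran-2(5H)-one, via lithium tetronate 32 (not isolated)
Conditions: LiN(SiMe3)2 (2.5 equiv), THF, −78 to −20 °C; then 1 M HCl, 0 °C
Reagents that add atoms: LiN(SiMe3)2, C[Si](C)(C)[N-][Si](C)(C)C.[Li+] (lithium in 32 only)
Why: Dieckmann (intramolecular Claisen) condensation: deprotonation of the less hindered propionate CH2 and 5-exo-trig attack on the methyl ester form C3–C4, loss of methoxide and immediate deprotonation to tetronate 32 make the closure irreversible, and the low temperature together with the anionic ring protects the C5–H bond, so the R configuration is retained.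

**Compound list**
1 | (4R)-4-benzyl-3-propanoyl-1,3-oxazolidin-2-one | CCC(=O)N1[C@H](Cc2ccccc2)COC1=O | starting material
2 | allyl iodide (3-iodoprop-1-ene) | C=CCI | starting material
3 | sodium (Z)-enolate of 1 | C/C=C(\[O-])N1[C@H](Cc2ccccc2)COC1=O.[Na+] | intermediate
4 | (4R)-4-benzyl-3-[(2S)-2-methylpent-4-enoyl]-1,3-oxazolidin-2-one | C=CC[C@H](C)C(=O)N1[C@H](Cc2ccccc2)COC1=O | intermediate
5 | (2S)-N-methoxy-N,2-dimethylpent-4-enamide | C=CC[C@H](C)C(=O)N(C)OC | intermediate
6 | 3-bromofuran | Brc1ccoc1 | starting material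
7 | (2S)-5-(9-borabicyclo[3.3.1]nonan-9-yl)-N-methoxy-N,2-dimethylpentanamide | CON(C)C(=O)[C@@H](C)CCCB1C2CCCC1CCC2 | intermediate
8 | (2S)-5-(furan-3-yl)-N-methoxy-N,2-dimethylpentanamide | CON(C)C(=O)[C@@H](C)CCCc1ccoc1 | intermediate
9 | (2S)-5-(furan-3-yl)-2-methylpentanal | O=C[C@@H](C)CCCc1ccoc1 | intermediate
10 | (triphenylphosphoranylidene)acetaldehyde | O=CC=P(c1ccccc1)(c1ccccc1)c1ccccc1 | starting material
11 | (2E,4S)-7-(furan-3-yl)-4-methylhept-2-enal | O=C/C=C/[C@@H](C)CCCc1ccoc1 | intermediate
12 | isopropenylmagnesium bromide (THF solution) | C=C(C)[Mg]Br | starting material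
13 | (4E,6S)-9-(furan-3-yl)-2,6-dimethylnona-1,4-dien-3-ol, both C3 epimers | C=C(C)C(O)/C=C/[C@@H](C)CCCc1ccoc1 | intermediate
14 | triethyl orthoacetate | CCOC(C)(OCC)OCC | starting material
15 | 3-[(4S,5E)-7-(1,1-diethoxyethoxy)-4,8-dimethylnona-5,8-dien-1-yl]furan (mixed orthoester) | CCOC(C)(OCC)OC(C(C)=C)/C=C/[C@@H](C)CCCc1ccoc1 | intermediate
16 | 3-[(4S,5E)-7-[(1-ethoxyethenyl)oxy]-4,8-dimethylnona-5,8-dien-1-yl]furan (ketene acetal) | C=C(OCC)OC(C(C)=C)/C=C/[C@@H](C)CCCc1ccoc1 | intermediate
17 | ethyl (4E,6E,8S)-11-(furan-3-yl)-4,8-dimethylundeca-4,6-dienoate | CCOC(=O)CC/C(C)=C/C=C/[C@@H](C)CCCc1ccoc1 | intermediate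
18 | (4E,6E,8S)-11-(furan-3-yl)-4,8-dimethylundeca-4,6-dienal | O=CCC/C(C)=C/C=C/[C@@H](C)CCCc1ccoc1 | intermediate
19 | (6E,8E,10S)-13-(furan-3-yl)-2,6,10-trimethyltrideca-1,6,8-trien-3-ol, both C3 epimers | C=C(C)C(O)CC/C(C)=C/C=C/[C@@H](C)CCCc1ccoc1 | intermediate
20 | 3-[(4S,5E,7E)-11-(1,1-diethoxyethoxy)-4,8,12-trimethyltrideca-5,7,12-trien-1-yl]furan (mixed orthoester) | CCOC(C)(OCC)OC(C(C)=C)CC/C(C)=C/C=C/[C@@H](C)CCCc1ccoc1 | intermediate
21 | 3-[(4S,5E,7E)-11-[(1-ethoxyethenyl)oxy]-4,8,12-trimethyltrideca-5,7,12-trien-1-yl]furan (ketene acetal) | C=C(OCC)OC(C(C)=C)CC/C(C)=C/C=C/[C@@H](C)CCCc1ccoc1 | intermediate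
22 | ethyl (4E,8E,10E,12S)-15-(furan-3-yl)-4,8,12-trimethylpentadeca-4,8,10-trienoate | CCOC(=O)CC/C(C)=C/CC/C(C)=C/C=C/[C@@H](C)CCCc1ccoc1 | intermediate
23 | (4E,8E,10E,12S)-15-(furan-3-yl)-4,8,12-trimethylpentadeca-4,8,10-trienoic acid | OC(=O)CC/C(C)=C/CC/C(C)=C/C=C/[C@@H](C)CCCc1ccoc1 | intermediate
24 | (4R)-4-benzyl-1,3-oxazolidin-2-one | O=C1OC[C@@H](Cc2ccccc2)N1 | starting material
25 | mixed anhydride of 23 and pivalic acid | CC(C)(C)C(=O)OC(=O)CC/C(C)=C/CC/C(C)=C/C=C/[C@@H](C)CCCc1ccoc1 | intermediate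
26 | (4R)-4-benzyl-3-[(4E,8E,10E,12S)-15-(furan-3-yl)-4,8,12-trimethylpentadeca-4,8,10-trienoyl]-1,3-oxazolidin-2-one | O=C(CC/C(C)=C/CC/C(C)=C/C=C/[C@@H](C)CCCc1ccoc1)N1[C@H](Cc2ccccc2)COC1=O | intermediate
27 | sodium (Z)-enolate of 26 | [O-]/C(=C\C/C(C)=C/CC/C(C)=C/C=C/[C@@H](C)CCCc1ccoc1)N1[C@H](Cc2ccccc2)COC1=O.[Na+] | intermediate
28 | (4R)-4-benzyl-3-[(2R,4E,8E,10E,12S)-15-(furan-3-yl)-2-hydroxy-4,8,12-trimethylpentadeca-4,8,10-trienoyl]-1,3-oxazolidin-2-one | O=C([C@H](O)C/C(C)=C/CC/C(C)=C/C=C/[C@@H](C)CCCc1ccoc1)N1[C@H](Cc2ccccc2)COC1=O | intermediate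
29 | methyl (2R,4E,8E,10E,12S)-15-(furan-3-yl)-2-hydroxy-4,8,12-trimethylpentadeca-4,8,10-trienoate | COC(=O)[C@H](O)C/C(C)=C/CC/C(C)=C/C=C/[C@@H](C)CCCc1ccoc1 | intermediate
30 | propanoyl chloride | CCC(=O)Cl | starting material
31 | methyl (2R,4E,8E,10E,12S)-15-(furan-3-yl)-4,8,12-trimethyl-2-(propanoyloxy)pentadeca-4,8,10-trienoate | CCC(=O)O[C@H](C/C(C)=C/CC/C(C)=C/C=C/[C@@H](C)CCCc1ccoc1)C(=O)OC | intermediate
32 | lithium salt of 33 (lithium tetronate) | CC1=C([O-])[C@@H](C/C(C)=C/CC/C(C)=C/C=C/[C@@H](C)CCCc2ccoc2)OC1=O.[Li+] | intermediate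
33 | (5R)-5-[(2E,6E,8E,10S)-13-(furan-3-yl)-2,6,10-trimethyltrideca-2,6,8-trien-1-yl]-4-hydroxy-3-methylfuran-2(5H)-one | CC1=C(O)[C@@H](C/C(C)=C/CC/C(C)=C/C=C/[C@@H](C)CCCc2ccoc2)OC1=O | target

Total step count: 16. Longest linear sequence: 16 steps (1 to 33).

**Steps most likely to fail**

Step 7. Rearrangement through the C13=C14 arm may compete. The acid may also ionise the doubly allylic C12–O bond, with allylic transposition or loss of water. The fallback sets out from enal 11 and builds C11=C12 by olefination instead of rearrangement. Stabilised Wittig reaction with ethyl 2-(triphenylphosphoranylidene)propanoate (CH2Cl2, rt) should give ethyl (2E,4E,6S)-9-(furan-3-yl)-2,6-dimethylnona-2,4-dienoate F1. Reduction with i-Bu2AlH should give (2E,4E,6S)-9-(furan-3-yl)-2,6-dimethylnona-2,4-dien-1-ol F2. CBr4/PPh3 then converts it into 3-[(4S,5E,7E)-9-bromo-4,8-dimethylnona-5,7-dien-1-yl]furan F3. SN2 alkylation of F3 with the copper-modified lithium enolate of ethyl acetate (LiN(i-Pr)2, CuI, THF, −78 to −30 °C) forms C9–C10 and comes back to the route at ester 17.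

Step 16. The base may remove the C5 proton, which is activated by both the ester and the acyloxy group. This would erode the C5 configuration or trigger acyl migration from oxygen to C5. The fallback sets out from hydroxy ester 29, forms C3–C4 intermolecularly and closes the ring by lactonisation (O1–C2). Silylation (Et3SiCl, imidazole, CH2Cl2) gives methyl (2R,4E,8E,10E,12S)-15-(furan-3-yl)-4,8,12-trimethyl-2-[(triethylsilyl)oxy]pentadeca-4,8,10-trienoate F4. Crossed Claisen condensation with excess lithium enolate of ethyl propanoate (LiN(i-Pr)2, THF, −78 °C) should give ethyl (4R,6E,10E,12E,14S)-17-(furan-3-yl)-2,6,10,14-tetramethyl-3-oxo-4-[(triethylsilyl)oxy]heptadeca-6,10,12-trienoate F5, which is held in the flask as its stabilised enolate. Bu4NF in THF then removes the silyl group, and the freed C5 alkoxide lactonises onto the ethyl ester. After mild acidification this comes back at target 33.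

Step 5. The ylide may olefinate the product a second time, and prolonged heating may epimerise the α-stereocentre of the aldehyde by enolisation. The fallback sets out from aldehyde 9 and reverses the polarity at C13. Takai olefination (CHI3, CrCl2, THF/dioxane, 0 °C) should give 3-[(4S,5E)-6-iodo-4-methylhex-5-en-1-yl]furan F6. Nozaki–Hiyama–Kishi coupling of F6 with methacrolein (CrCl2, NiCl2 cat., DMF, rt) forms C12–C13 under neutral conditions and comes back at carbinol 13, bypassing enal 11 and step 6.

**Further compounds**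
F1 | step 7 | ethyl (2E,4E,6S)-9-(furan-3-yl)-2,6-dimethylnona-2,4-dienoate | CCOC(=O)/C(C)=C/C=C/[C@@H](C)CCCc1ccoc1
F2 | step 7 | (2E,4E,6S)-9-(furan-3-yl)-2,6-dimethylnona-2,4-dien-1-ol | OC/C(C)=C/C=C/[C@@H](C)CCCc1ccoc1
F3 | step 7 | 3-[(4S,5E,7E)-9-bromo-4,8-dimethylnona-5,7-dien-1-yl]furan | BrC/C(C)=C/C=C/[C@@H](C)CCCc1ccoc1
F4 | step 16 | methyl (2R,4E,8E,10E,12S)-15-(furan-3-yl)-4,8,12-trimethyl-2-[(triethylsilyl)oxy]pentadeca-4,8,10-trienoate | COC(=O)[C@@H](C/C(C)=C/CC/C(C)=C/C=C/[C@@H](C)CCCc1ccoc1)O[Si](CC)(CC)CC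
F5 | step 16 | ethyl (4R,6E,10E,12E,14S)-17-(furan-3-yl)-2,6,10,14-tetramethyl-3-oxo-4-[(triethylsilyl)oxy]heptadeca-6,10,12-trienoate (C2 epimers) | CCOC(=O)C(C)C(=O)[C@@H](C/C(C)=C/CC/C(C)=C/C=C/[C@@H](C)CCCc1ccoc1)O[Si](CC)(CC)CC
F6 | step 5 | 3-[(4S,5E)-6-iodo-4-methylhex-5-en-1-yl]furan | I/C=C/[C@@H](C)CCCc1ccoc1
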